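The seven-membered ring (daucane numbering) is disconnected at C6–C7 and C1–C10 into a three-carbon unit C6–C5–C1, held in a cyclopentenyl acylsilane that already carries the C2 oxygen and the C4 carbinol, and a four-carbon unit C7–C10, the lithium enolate of a β-silyloxy enone. A Brook-rearrangement-mediated anionic [3+4] annulation forms both bonds in one operation through a temporary cyclopropane bond C6–C8 that an oxy-Cope rearrangement cleaves. It exploits the C8=C9 alkene of the seven-membered ring, flanked by the C6 oxygen and the quaternary C1: the rearrangement leaves an enolate at C8 (later the methyl-bearing alkene) and a silyl enol ether at C6.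

Key step: step 9

Remark: daucane numbering is used for all bicyclic compounds (C1 quaternary carbon with the methyl group, C2 acetate carbon, C3, C4 carbinol carbon with isopropyl, C5 ring-fusion CH, C6 angelate carbon, C7, C8 methyl-bearing alkene carbon, C9, C10 benzoate carbon); β is the face of the C1 methyl group, and the skeleton name implies 1β-methyl and 4α-isopropyl. The C2 and C10 oxygens are carried with the wrong configuration on purpose, as control elements, and are reset in steps 15, 16 and 18.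

Step 1
Reactants: 1 (R)-4-(tert-butyldimethylsilyloxy)cyclopent-2-en-1-one
Product: 2 (3R,4R)-4-(tert-butyldimethylsilyloxy)-3-methyl-1-(trimethylsilyloxy)cyclopent-1-ene
Conditions: Me2CuLi, TMSCl, THF, −78 °C; Et3N, aq. NaHCO3
Reagents that add atoms: lithium dimethylcuprate, [Li+].C[Cu-]C; chlorotrimethylsilane, C[Si](C)(C)Cl
Why: Cuprate conjugate addition should occur anti to the silyloxy group, and O-silylation of the enolate in situ fixes the enol ether regiochemistry for step 2.

Step 2
Reactants: 2 silyl enol ether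
Product: 3 (R)-4-(tert-butyldimethylsilyloxy)-3-methylcyclopent-2-en-1-one
Conditions: Pd(OAc)2 (10 mol %), O2 (1 atm), DMSO, rt
Reagents that add atoms: none
Why: Saegusa–Ito oxidation: the palladium enolate can only undergo β-hydride elimination towards the methyl-bearing carbon, which restores the enone with the methyl group on the β-carbon and leaves the silyloxy stereocentre untouched.

Step 3
Reactants: 3 enone
Product: 5 (R)-2-bromo-4-(tert-butyldimethylsilyloxy)-3-methylcyclopent-2-en-1-one, via trans-2,3-dibromoketone 4 (not isolated)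
Conditions: Br2, CH2Cl2, 0 °C; then Et3N, 0 °C to rt
Reagents that add atoms: bromine, BrBr
Why: Bromination–dehydrobromination: bromine adds across the enone and the amine removes the acidic α-hydrogen with loss of the β-bromide, leaving the α-bromoenone (either anti dibromide gives 5).

Step 4
Reactants: 5 α-bromoenone
Product: 6 (1R,4R)-2-bromo-4-(tert-butyldimethylsilyloxy)-3-methyl-1-(propan-2-yl)cyclopent-2-en-1-ol
Conditions: iPrMgCl, CeCl3, THF, −78 °C
Reagents that add atoms: isopropylmagnesium chloride, CC(C)[Mg]Cl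
Why: 1,2-Addition of the organocerium reagent avoids enolisation and halogen–metal exchange and should take place on the carbonyl face anti to the silyloxy group, so that the new hydroxyl is cis to it (this is the final C4 configuration).

Step 5
Reactants: 6 tertiary alcohol
Product: 7 (1R,4R)-2-bromo-4-(tert-butyldimethylsilyloxy)-3-methyl-1-(propan-2-yl)-1-(triethylsilyloxy)cyclopent-2-ene
Conditions: TESOTf, 2,6-lutidine, CH2Cl2, −78 to 0 °C
Reagents that add atoms: triethylsilyl trifluoromethanesulfonate, CC[Si](CC)(CC)OS(=O)(=O)C(F)(F)F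
Why: Silyl ether formation with a silyl triflate and a hindered base masks the tertiary allylic alcohol for the organolithium steps.

Step 6
Reactants: 7 vinyl bromide
Product: 9 [(3R,5R)-3-(tert-butyldimethylsilyloxy)-2-methyl-5-(propan-2-yl)-5-(triethylsilyloxy)cyclopent-1-en-1-yl](morpholin-4-yl)methanone, via vinyllithium 8 (not isolated)
Conditions: t-BuLi (2.1 equiv), THF, −78 °C; morpholine-4-carbonyl chloride, −78 to 0 °C
Reagents that add atoms: morpholine-4-carbonyl chloride, O=C(Cl)N1CCOCC1
Why: Bromine–lithium exchange gives the tetrasubstituted vinyllithium, which is acylated by the carbamoyl chloride (nucleophilic acyl substitution); the new carbonyl carbon is C6 of the target.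

Step 7
Reactants: 9 morpholine amide
Product: 10 [(3R,5R)-3-(tert-butyldimethylsilyloxy)-2-methyl-5-(propan-2-yl)-5-(triethylsilyloxy)cyclopent-1-en-1-yl](dimethylphenylsilyl)methanone
Conditions: PhMe2SiLi, THF, −78 °C; aq. NH4Cl
Reagents that add atoms: dimethylphenylsilyllithium, [Li][Si](C)(C)c1ccccc1
Why: Acylsilane synthesis from a morpholine amide: the silyl anion adds once to give a tetrahedral lithium hemiaminal that collapses only on work-up, so over-addition is avoided.

Step 8
Reactants: 11 but-3-yn-2-one; 12 tert-butyldimethylsilanol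
Product: 13 (E)-4-(tert-butyldimethylsilyloxy)but-3-en-2-one
Conditions: PBu3 (5 mol %), CH2Cl2, 0 °C to rt
Reagents that add atoms: none
Why: Phosphine-catalysed oxa-Michael addition of the silanol to the ynone should give the thermodynamically preferred E β-silyloxy enone.

Step 9
Reactants: 10 acylsilane; 13 β-silyloxy enone
Product: 17 2β,10α-bis(tert-butyldimethylsilyloxy)-6-(dimethylphenylsilyloxy)-4β-(triethylsilyloxy)-14-nordauca-5,8-dien-8-yl trifluoromethanesulfonate, via lithium dienolate 14 (not isolated), via cis-dialkenylcyclopropanediolate 15 (not isolated), via lithium cycloheptadienolate 16 (not isolated)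
Conditions: 13, LiN(iPr)2 (LDA), THF, −78 °C; add 10, −78 to −30 °C; PhNTf2, −78 to 0 °C
Reagents that add atoms: N-phenylbis(trifluoromethanesulfonimide), O=S(=O)(N(c1ccccc1)S(=O)(=O)C(F)(F)F)C(F)(F)F
Why: Enolate 14 adds through C7 to the acylsilane carbonyl (C6), the α-silyl alkoxide undergoes 1,2-Brook rearrangement and the resulting siloxyallyl anion closes onto the C8 carbonyl to give cis-dialkenylcyclopropanediolate 15, whose alkoxide-accelerated Cope rearrangement forms C1–C10 while breaking the temporary C6–C8 bond, and the regiodefined C8 enolate 16 is trapped on oxygen by PhNTf2. The closest known reaction type is the Brook-rearrangement-mediated [3+4] annulation of acryloylsilanes with lithium enolates of alkenyl methyl ketones. The temporary three-membered ring closes in a 3-exo-trig mode (carbanion onto carbonyl), whereas the seven-membered ring is not closed end to end but arises by [3,3]-sigmatropic ring enlargement of that cyclopropane through a boat transition state. The quaternary C1 is set by approach of C10 to the cyclopentene face anti to the adjacent C2 silyloxy group (methyl β), and C10 is set relative to C1 by the boat geometry together with the E enol ether, which should place the C10 silyloxy group cis to C2 and trans to the methyl (α). The step needs attack at the acylsilane carbonyl and not at the tetrasubstituted alkene, a cis arrangement of the two alkenyl groups and a single enolate regioisomer; the high electrophilicity of the acylsilane, the intramolecular Brook/closure sequence and the sigmatropic origin of the C8=C9 enolate should secure these. Only one inward substituent (the C1 methyl) sits in the boat, which the anionic acceleration should tolerate below 0 °C.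

Step 10
Reactants: 17 enol triflate
Product: 18 2β,10α-bis(tert-butyldimethylsilyloxy)-6-(dimethylphenylsilyloxy)-4β-(triethylsilyloxy)dauca-5,8-diene
Conditions: MeMgBr, Fe(acac)3 (5 mol %), THF/NMP, −30 °C
Reagents that add atoms: methylmagnesium bromide, C[Mg]Br
Why: Iron-catalysed cross-coupling of the alkenyl triflate with the methyl Grignard reagent installs the C8 methyl group with the alkene fixed at C8=C9, and silyl ethers and the silyl enol ether should be inert at this temperature.

Step 11
Reactants: 18 silyl enol ether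
Product: 19 2β,10α-bis(tert-butyldimethylsilyloxy)-4β-hydroxy-5α-H-dauc-8-en-6-one
Conditions: HF·pyridine, pyridine, THF, 0 °C
Reagents that add atoms: none
Why: Selective desilylation: fluoride should cleave the silyl enol ether and the tertiary triethylsilyl ether before the two hindered secondary TBS ethers and without the acid that would ionise the C4 oxygen, and protonation at C5 should give the trans-fused ketone, expected to be favoured because C6 then stands anti to the C4 isopropyl group and correctable by enolisation.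

Step 12
Reactants: 19 β-hydroxy ketone
Product: 20 2β,10α-bis(tert-butyldimethylsilyloxy)dauc-8-ene-4β,6α-diol
Conditions: Me4NBH(OAc)3, MeCN/AcOH, −20 °C
Reagents that add atoms: none
Why: Hydroxyl-directed reduction (Evans–Saksena type): the C4 hydroxyl binds the triacetoxyborohydride and delivers hydride internally to the C6 ketone, which should give the 1,3-anti diol with the C6 hydroxyl α.

Step 13
Reactants: 20 diol; 21 angelic acid
Product: 22 6α-angeloyloxy-2β,10α-bis(tert-butyldimethylsilyloxy)dauc-8-en-4β-ol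
Conditions: 21, 2,4,6-trichlorobenzoyl chloride, Et3N, toluene, rt; then 20, DMAP (cat.), toluene, 70 °C
Reagents that add atoms: none
Why: Yamaguchi esterification: the mixed anhydride acylates the only secondary hydroxyl (C6) while the tertiary C4 hydroxyl is too hindered, and these conditions are the ones under which the Z geometry of angelates is normally kept.

Step 14
Reactants: 22 angelate
Product: 23 6α-angeloyloxydauc-8-ene-2β,4β,10α-triol
Conditions: HF·pyridine, THF, rt
Reagents that add atoms: none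
Why: Fluoride-mediated desilylation removes both secondary TBS ethers without touching the ester or the tertiary alcohol.

Step 15
Reactants: 23 triol
Product: 24 6α-angeloyloxy-4β-hydroxydauc-8-ene-2,10-dione
Conditions: Dess–Martin periodinane, CH2Cl2, 0 °C to rt
Reagents that add atoms: none
Why: Dess–Martin oxidation converts both secondary alcohols into ketones (the tertiary alcohol cannot be oxidised), erasing the C2 and C10 configurations that served only to steer steps 4 and 9.

Step 16
Reactants: 24 diketone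
Product: 25 6α-angeloyloxy-2α,4β-dihydroxydauc-8-en-10-one
Conditions: Me4NBH(OAc)3, MeCN/AcOH, −20 °C
Reagents that add atoms: none
Why: Hydroxyl-directed reduction: only the C2 ketone lies β to the C4 hydroxyl, so hydride should be delivered to its β-face to give the 2α-alcohol (trans-1,3-diol on the five-membered ring), while the C10 enone has no directing group and is not reduced by this mild reagent.

Step 17
Reactants: 25 hydroxy enone
Product: 26 2α-acetoxy-6α-angeloyloxy-4β-hydroxydauc-8-en-10-one
Conditions: Ac2O, pyridine, DMAP (cat.), CH2Cl2, 0 °C to rt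
Reagents that add atoms: acetic anhydride, CC(=O)OC(C)=O
Why: DMAP-catalysed acetylation of the only secondary hydroxyl; the tertiary C4 hydroxyl should not react under these mild conditions.

Step 18
Reactants: 26 enone
Product: 27 2α-acetoxy-6α-angeloyloxydauc-8-ene-4β,10β-diol
Conditions: NaBH4, CeCl3·7H2O, MeOH, −40 °C
Reagents that add atoms: none
Why: Luche reduction gives 1,2-reduction of the enone, and hydride should arrive on the α-face, anti to the methyl group on the adjacent quaternary C1, so that the C10 hydroxyl is β.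

Step 19
Reactants: 27 allylic alcohol
Product: 28 2α-acetoxy-6α-angeloyloxy-10β-benzoyloxydauc-8-en-4β-ol (CNP0248576.1)
Conditions: BzCl, pyridine, DMAP (cat.), CH2Cl2, 0 °C to rt
Reagents that add atoms: benzoyl chloride, O=C(Cl)c1ccccc1
Why: DMAP-catalysed benzoylation of the single secondary (allylic) hydroxyl; the tertiary C4 hydroxyl stays free.

Compound list
1 | (R)-4-(tert-butyldimethylsilyloxy)cyclopent-2-en-1-one | O=C1C=C[C@H](O[Si](C)(C)C(C)(C)C)C1 | starting material
2 | (3R,4R)-4-(tert-butyldimethylsilyloxy)-3-methyl-1-(trimethylsilyloxy)cyclopent-1-ene (methyl trans to the silyloxy group) | C[Si](C)(C)OC1=C[C@@H](C)[C@H](O[Si](C)(C)C(C)(C)C)C1 | intermediate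
3 | (R)-4-(tert-butyldimethylsilyloxy)-3-methylcyclopent-2-en-1-one | O=C1C=C(C)[C@H](O[Si](C)(C)C(C)(C)C)C1 | intermediate
4 | 2,3-trans-dibromo-4-(tert-butyldimethylsilyloxy)-3-methylcyclopentan-1-one (3-bromine anti to the silyloxy group; not isolated) | O=C1C[C@@H](O[Si](C)(C)C(C)(C)C)[C@](C)(Br)[C@H]1Br | intermediate
5 | (R)-2-bromo-4-(tert-butyldimethylsilyloxy)-3-methylcyclopent-2-en-1-one | BrC1=C(C)[C@H](O[Si](C)(C)C(C)(C)C)CC1=O | intermediate
6 | (1R,4R)-2-bromo-4-(tert-butyldimethylsilyloxy)-3-methyl-1-(propan-2-yl)cyclopent-2-en-1-ol (hydroxyl cis to the silyloxy group) | BrC1=C(C)[C@H](O[Si](C)(C)C(C)(C)C)C[C@@]1(O)C(C)C | intermediate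
7 | (1R,4R)-2-bromo-4-(tert-butyldimethylsilyloxy)-3-methyl-1-(propan-2-yl)-1-(triethylsilyloxy)cyclopent-2-ene | BrC1=C(C)[C@H](O[Si](C)(C)C(C)(C)C)C[C@@]1(O[Si](CC)(CC)CC)C(C)C | intermediate
8 | vinyllithium from 7 (not isolated) | [Li]C1=C(C)[C@H](O[Si](C)(C)C(C)(C)C)C[C@@]1(O[Si](CC)(CC)CC)C(C)C | intermediate
9 | [(3R,5R)-3-(tert-butyldimethylsilyloxy)-2-methyl-5-(propan-2-yl)-5-(triethylsilyloxy)cyclopent-1-en-1-yl](morpholin-4-yl)methanone | O=C(N2CCOCC2)C1=C(C)[C@H](O[Si](C)(C)C(C)(C)C)C[C@@]1(O[Si](CC)(CC)CC)C(C)C | intermediate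
10 | [(3R,5R)-3-(tert-butyldimethylsilyloxy)-2-methyl-5-(propan-2-yl)-5-(triethylsilyloxy)cyclopent-1-en-1-yl](dimethylphenylsilyl)methanone | O=C([Si](C)(C)c2ccccc2)C1=C(C)[C@H](O[Si](C)(C)C(C)(C)C)C[C@@]1(O[Si](CC)(CC)CC)C(C)C | intermediate
11 | but-3-yn-2-one | CC(=O)C#C | starting material
12 | tert-butyldimethylsilanol | CC(C)(C)[Si](C)(C)O | starting material
13 | (E)-4-(tert-butyldimethylsilyloxy)but-3-en-2-one | CC(=O)/C=C/O[Si](C)(C)C(C)(C)C | intermediate
14 | lithium (E)-4-(tert-butyldimethylsilyloxy)buta-1,3-dien-2-olate (not isolated) | [Li]OC(=C)/C=C/O[Si](C)(C)C(C)(C)C | intermediate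
15 | lithium cyclopropanolate carrying C8–OLi with the (E)-2-silyloxyvinyl group and C6–OSiMe2Ph with the cyclopentenyl group, the two alkenyl groups cis (not isolated) | [Li]O[C@]1(/C=C/O[Si](C)(C)C(C)(C)C)C[C@@]1(O[Si](C)(C)c2ccccc2)C3=C(C)[C@H](O[Si](C)(C)C(C)(C)C)C[C@@]3(O[Si](CC)(CC)CC)C(C)C | intermediate
16 | lithium 2β,10α-bis(tert-butyldimethylsilyloxy)-6-(dimethylphenylsilyloxy)-4β-(triethylsilyloxy)-14-nordauca-5,8-dien-8-olate (not isolated) | [Li]OC1=C[C@@H](O[Si](C)(C)C(C)(C)C)[C@@]2(C)[C@H](O[Si](C)(C)C(C)(C)C)C[C@@](O[Si](CC)(CC)CC)(C(C)C)C2=C(O[Si](C)(C)c3ccccc3)C1 | intermediate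
17 | 2β,10α-bis(tert-butyldimethylsilyloxy)-6-(dimethylphenylsilyloxy)-4β-(triethylsilyloxy)-14-nordauca-5,8-dien-8-yl trifluoromethanesulfonate | FC(F)(F)S(=O)(=O)OC1=C[C@@H](O[Si](C)(C)C(C)(C)C)[C@@]2(C)[C@H](O[Si](C)(C)C(C)(C)C)C[C@@](O[Si](CC)(CC)CC)(C(C)C)C2=C(O[Si](C)(C)c3ccccc3)C1 | intermediate
18 | 2β,10α-bis(tert-butyldimethylsilyloxy)-6-(dimethylphenylsilyloxy)-4β-(triethylsilyloxy)dauca-5,8-diene | CC1=C[C@@H](O[Si](C)(C)C(C)(C)C)[C@@]2(C)[C@H](O[Si](C)(C)C(C)(C)C)C[C@@](O[Si](CC)(CC)CC)(C(C)C)C2=C(O[Si](C)(C)c3ccccc3)C1 | intermediate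
19 | 2β,10α-bis(tert-butyldimethylsilyloxy)-4β-hydroxy-5α-H-dauc-8-en-6-one | O=C1CC(C)=C[C@@H](O[Si](C)(C)C(C)(C)C)[C@@]2(C)[C@H](O[Si](C)(C)C(C)(C)C)C[C@@](O)(C(C)C)[C@H]12 | intermediate
20 | 2β,10α-bis(tert-butyldimethylsilyloxy)dauc-8-ene-4β,6α-diol | O[C@H]1CC(C)=C[C@@H](O[Si](C)(C)C(C)(C)C)[C@@]2(C)[C@H](O[Si](C)(C)C(C)(C)C)C[C@@](O)(C(C)C)[C@H]12 | intermediate
21 | angelic acid, (Z)-2-methylbut-2-enoic acid | C/C=C(/C)C(=O)O | starting material
22 | 6α-angeloyloxy-2β,10α-bis(tert-butyldimethylsilyloxy)dauc-8-en-4β-ol | C/C=C(/C)C(=O)O[C@H]1CC(C)=C[C@@H](O[Si](C)(C)C(C)(C)C)[C@@]2(C)[C@H](O[Si](C)(C)C(C)(C)C)C[C@@](O)(C(C)C)[C@H]12 | intermediate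
23 | 6α-angeloyloxydauc-8-ene-2β,4β,10α-triol | C/C=C(/C)C(=O)O[C@H]1CC(C)=C[C@@H](O)[C@@]2(C)[C@H](O)C[C@@](O)(C(C)C)[C@H]12 | intermediate
24 | 6α-angeloyloxy-4β-hydroxydauc-8-ene-2,10-dione | C/C=C(/C)C(=O)O[C@H]1CC(C)=CC(=O)[C@@]2(C)C(=O)C[C@@](O)(C(C)C)[C@H]12 | intermediate
25 | 6α-angeloyloxy-2α,4β-dihydroxydauc-8-en-10-one | C/C=C(/C)C(=O)O[C@H]1CC(C)=CC(=O)[C@@]2(C)[C@@H](O)C[C@@](O)(C(C)C)[C@H]12 | intermediate
26 | 2α-acetoxy-6α-angeloyloxy-4β-hydroxydauc-8-en-10-one | C/C=C(/C)C(=O)O[C@H]1CC(C)=CC(=O)[C@@]2(C)[C@@H](OC(C)=O)C[C@@](O)(C(C)C)[C@H]12 | intermediate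
27 | 2α-acetoxy-6α-angeloyloxydauc-8-ene-4β,10β-diol | C/C=C(/C)C(=O)O[C@H]1CC(C)=C[C@H](O)[C@@]2(C)[C@@H](OC(C)=O)C[C@@](O)(C(C)C)[C@H]12 | intermediate
28 | 2α-acetoxy-6α-angeloyloxy-10β-benzoyloxydauc-8-en-4β-ol (CNP0248576.1) | C/C=C(/C)C(=O)O[C@H]1CC(C)=C[C@H](OC(=O)c2ccccc2)[C@@]2(C)[C@@H](OC(C)=O)C[C@@](O)(C(C)C)[C@H]12 | target

Total step count: 19. Longest linear sequence: 18 steps (steps 1–7 and 9–19, from 1); step 8 is a one-step side branch.

Steps most likely to fail

Step 9. The enolate may attack the congested acylsilane carbonyl too slowly, the Brook anion may be diverted into a five-membered carbocycle, or the two substituted ring carbons next to the reacting alkene may give poor facial discrimination. The fallback builds the C4 carbinol after the ring; it sets out from 5 and returns at 19. Bromoenone 5 is ketalised (1,2-bis(trimethylsilyloxy)ethane, TMSOTf cat.) to (R)-6-bromo-8-(tert-butyldimethylsilyloxy)-7-methyl-1,4-dioxaspiro[4.4]non-6-ene F1. Lithiation and acylation as in step 6 give the morpholine amide F2, and tert-butyldiphenylsilyllithium converts it into the less hindered, acid-stable acylsilane F3. The same [3+4] annulation with 14 and PhNTf2 then gives the 4,4-ethylenedioxy enol triflate F4, with the face chosen by the C2 silyloxy group alone. Methylation as in step 10 gives the diene F5, and PPTS in wet acetone unmasks the C4 ketone as the vinylogous silyl ester F6. iPrMgCl/CeCl3 should add to this carbonyl from the α-face, anti to the C1 methyl and the C2 silyloxy group, to give the 4β-carbinol F7. Buffered TBAF (AcOH) then cleaves the silyl enol ether to give 19.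

Step 7. The silyl anion may fail to add to the very hindered amide carbonyl or may attack the silyl ethers instead. The fallback sets out from 7 and returns at 10. Bromide 7 is lithiated (t-BuLi) and formylated with DMF to give the enal F8. PhMe2SiLi adds 1,2 to the unhindered formyl group to give the α-silyl allylic alcohol F9 (both carbinol epimers). Oxidation (Dess–Martin periodinane or Swern) gives acylsilane 10.

Step 13. Acylation of the hindered C6 hydroxyl may stall, or forcing conditions may isomerise the angelate to the tiglate. The fallback builds the Z-alkene on the substrate; it sets out from 20 and returns at 22. Diol 20 is esterified (DCC, DMAP) with 2-[bis(2,2,2-trifluoroethoxy)phosphoryl]propanoic acid to give the 6α-phosphonopropanoate F10. A Still–Gennari olefination (KN(SiMe3)2, 18-crown-6, acetaldehyde, THF, −78 °C) then gives angelate 22.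

Further compounds
F1 | step 9 | (R)-6-bromo-8-(tert-butyldimethylsilyloxy)-7-methyl-1,4-dioxaspiro[4.4]non-6-ene | BrC1=C(C)[C@H](O[Si](C)(C)C(C)(C)C)CC12OCCO2
F2 | step 9 | [(R)-8-(tert-butyldimethylsilyloxy)-7-methyl-1,4-dioxaspiro[4.4]non-6-en-6-yl](morpholin-4-yl)methanone | O=C(N2CCOCC2)C1=C(C)[C@H](O[Si](C)(C)C(C)(C)C)CC13OCCO3
F3 | step 9 | [(R)-8-(tert-butyldimethylsilyloxy)-7-methyl-1,4-dioxaspiro[4.4]non-6-en-6-yl](tert-butyldiphenylsilyl)methanone | O=C([Si](c2ccccc2)(c3ccccc3)C(C)(C)C)C1=C(C)[C@H](O[Si](C)(C)C(C)(C)C)CC14OCCO4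
F4 | step 9 | 2β,10α-bis(tert-butyldimethylsilyloxy)-6-(tert-butyldiphenylsilyloxy)-4,4-ethylenedioxy-4-deisopropyl-14-nordauca-5,8-dien-8-yl trifluoromethanesulfonate | FC(F)(F)S(=O)(=O)OC1=C[C@@H](O[Si](C)(C)C(C)(C)C)[C@@]2(C)[C@H](O[Si](C)(C)C(C)(C)C)CC3(OCCO3)C2=C(O[Si](c4ccccc4)(c5ccccc5)C(C)(C)C)C1
F5 | step 9 | 2β,10α-bis(tert-butyldimethylsilyloxy)-6-(tert-butyldiphenylsilyloxy)-4,4-ethylenedioxy-4-deisopropyldauca-5,8-diene | CC1=C[C@@H](O[Si](C)(C)C(C)(C)C)[C@@]2(C)[C@H](O[Si](C)(C)C(C)(C)C)CC3(OCCO3)C2=C(O[Si](c4ccccc4)(c5ccccc5)C(C)(C)C)C1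
F6 | step 9 | 2β,10α-bis(tert-butyldimethylsilyloxy)-6-(tert-butyldiphenylsilyloxy)-4-deisopropyldauca-5,8-dien-4-one | CC1=C[C@@H](O[Si](C)(C)C(C)(C)C)[C@@]2(C)[C@H](O[Si](C)(C)C(C)(C)C)CC(=O)C2=C(O[Si](c3ccccc3)(c4ccccc4)C(C)(C)C)C1
F7 | step 9 | 2β,10α-bis(tert-butyldimethylsilyloxy)-6-(tert-butyldiphenylsilyloxy)dauca-5,8-dien-4β-ol | CC1=C[C@@H](O[Si](C)(C)C(C)(C)C)[C@@]2(C)[C@H](O[Si](C)(C)C(C)(C)C)C[C@@](O)(C(C)C)C2=C(O[Si](c3ccccc3)(c4ccccc4)C(C)(C)C)C1
F8 | step 7 | (3R,5R)-3-(tert-butyldimethylsilyloxy)-2-methyl-5-(propan-2-yl)-5-(triethylsilyloxy)cyclopent-1-ene-1-carbaldehyde | O=CC1=C(C)[C@H](O[Si](C)(C)C(C)(C)C)C[C@@]1(O[Si](CC)(CC)CC)C(C)C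
F9 | step 7 | [(3R,5R)-3-(tert-butyldimethylsilyloxy)-2-methyl-5-(propan-2-yl)-5-(triethylsilyloxy)cyclopent-1-en-1-yl](dimethylphenylsilyl)methanol (both carbinol epimers) | OC([Si](C)(C)c2ccccc2)C1=C(C)[C@H](O[Si](C)(C)C(C)(C)C)C[C@@]1(O[Si](CC)(CC)CC)C(C)C
F10 | step 13 | 6α-{2-[bis(2,2,2-trifluoroethoxy)phosphoryl]propanoyloxy}-2β,10α-bis(tert-butyldimethylsilyloxy)dauc-8-en-4β-ol (phosphonate α-carbon unassigned) | CC(C(=O)O[C@H]1CC(C)=C[C@@H](O[Si](C)(C)C(C)(C)C)[C@@]2(C)[C@H](O[Si](C)(C)C(C)(C)C)C[C@@](O)(C(C)C)[C@H]12)P(=O)(OCC(F)(F)F)OCC(F)(F)F
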